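I had no constants for these flasks, so I read one from the runs.

| setting | dawn | noon | summer | red | violet | ochre | amber |
|---|---|---|---|---|---|---|---|
| starting material | 20 mM | 20 mM | 20 mM | 20 mM | 20 mM | 20 mM (fed, over 1.0 h) | 20 mM (fed, over 1.0 h) |
| coupling partner | 2.5 equiv | 2.5 equiv | 2.5 equiv | 2.50 equiv | 2.50 equiv | 2.50 equiv | 2.50 equiv |
| second substrate | 1 equiv | 1 equiv | 1 equiv | 1.00 equiv (fed, over 1.0 h) | 1.00 equiv | 1.00 equiv | 1.00 equiv |
| third substrate | 0.50 equiv | 0.70 equiv | 1.1 equiv | 0.500 equiv | 0.500 equiv | 0.500 equiv | 0.500 equiv |
| temperature | 85 °C | 96 °C | 85 °C | 90 °C | 90 °C |  | 90 °C |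
| remark | run made earlier | run made earlier | run made earlier | all else is in the flask from the start; the feed brings no volume worth counting | everything together at the start | the addition at 60 °C, then warmed to 90 °C; the feed brings no volume worth counting | all else is in the flask from the start; the feed brings no volume worth counting |
| time |  |  |  | 80 min | 80 min | 80 min | 80 min |

- dawn (time / min: target / %, starting material / %): 6.00: 31.6, 66.1; 10.0: 31.9, 63.1; 20.0: 30.9, 60.2; 30.0: 29.8, 58.7; 50.0: 27.0, 57.0; 80.0: 23.7, 55.0
- noon (time / min: target / %, starting material / %): 15.0: 23.0, 59.8; 30.0: 20.4, 56.2; 50.0: 18.1, 55.0; 60.0: 17.2, 54.2; 80.0: 15.5, 54.0; 90.0: 15.3, 55.1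
- summer (time / min: target / %, starting material / %): 8.00: 24.3, 71.8; 12.0: 23.5, 69.2; 20.0: 23.7, 66.5; 40.0: 21.9, 63.4; 60.0: 19.8, 61.9; 90.0: 17.5, 59.2

(readings scatter by 0.5 percentage points)

- the numbers in the tables scatter with a standard deviation of 0.5 percentage points
- on the list of suspects stand: starting material + coupling partner <-> target; second substrate + coupling partner -> second product; third substrate + coupling partner -> third product; starting material <-> dormant form

1. which flask leads in amount of target, in percent of the starting material charged ("all alike" within 1.5 percentage points) (red / violet / ochre / amber / all alike)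
2. how much target is there at the end, in percent of the starting material charged: red
3. how much target is there at the end, in percent of the starting material charged: violet
4. how much target is there at the end, in percent of the starting material charged: ochre
5. how much target is there at the end, in percent of the starting material charged: amber

Dawn at 10.0 min read 0.301: that is my holding ratio, target over starting material per equivalent of free coupling partner, an apparent equilibrium constant. I took free partner as its charge less the third substrate's charge less the target. Summer at 8.00 min, with a larger third-substrate charge, read 0.293. I assumed the ratio holds unchanged at 90 °C.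

This is my note for whoever takes the bench. I solved two ends and joined them with the ratio. The late end is violet, hot for 80 min. I averaged dawn at 80.0 min and noon at 80.0 min. The missing fraction of the charge, which I counted as dormant form, came to 0.259. The ratio showed 0.510 equivalents of partner lost to the second substrate. Solving the ratio with those two losses gave violet 0.206 as target.

The early end is ochre. I counted its cold hour as nothing and its 20.0 min hot as dawn at 20.0 min averaged with noon at 15.0 min. That gave a gap of 0.131, a partner loss of 0.138 equivalents, and target 0.280. Do not warm ochre before its feed ends: with 80 min hot against 20.0 min, my reckoning put both losses higher, the gap and the partner loss. Red and amber sit at 90 °C from the start, and I placed them near violet.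

The forecast named ochre, with red 22.3%, violet 21%, ochre 27% (lower than mine) and amber 21.8%, holding that “the cold feed avoids both drains”.

The flasks gave ochre the lead: red 22.2%, violet 20.5%, ochre 27.0%, amber 21.4%. At the end, ochre held 13.1% as dormant form and violet 25.6%.

    starting material + coupling partner ⇌ target (K = 15.0 M⁻¹, k = 0.0850 M⁻¹ s⁻¹, Ea = 72.0 kJ mol⁻¹, ΔH = −18.0 kJ mol⁻¹)
    second substrate + coupling partner → second product (k = 0.00560 M⁻¹ s⁻¹, Ea = 68.0 kJ mol⁻¹)
    third substrate + coupling partner → third product (k = 0.930 M⁻¹ s⁻¹, Ea = 43.0 kJ mol⁻¹)
    starting material ⇌ dormant form (K = 0.540, k = 2.10 × 10⁻⁴ s⁻¹, Ea = 126 kJ mol⁻¹, ΔH = 0 kJ mol⁻¹)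
    (constants at 90 °C)

Violet's end, with 50.2% of its partner left, gives a holding ratio of 0.303. The neighbour of violet charged with 10.0 equiv of partner ended with 61.8% target, 26.0% starting material and 79.0% of its partner left, which gives 0.301.

All runs were computed on assumed constants; scatter was added.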